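**Assumption:** The target (C22H22O6) has no stereocentres or stereogenic axes, so "single enantiomer" is taken to mean the single achiral compound. The route has not been run; conditions are drawn from known reaction types.

## Retrosynthetic overview

1. Target 9 ⇒ 5-O-prenyl flavone 8 by a tandem para-Claisen–Cope rearrangement (O5 → C6 → C8). The prenyl ether protects the 5-OH and is also the latent 8-prenyl group.
2. 8 ⇒ chromone 6 + bromophenol 7: the C2–C1' bond is made by C2–H zincation and Negishi coupling, with no chalcone or diketone and no protecting group on the 4'-OH.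
3. 6 ⇒ acetophenone 3 + a one-carbon unit (DMF-DMA), so the pyranone is closed before any aryl group is present.
4. 3 ⇒ symmetric 2',6'-dihydroxy-4'-methoxyacetophenone 1 + prenyl bromide 2 (desymmetrising mono-O-prenylation).
5. Ring order: A ring purchased → C ring (pyranone) formed → B ring (purchased) attached by cross-coupling → prenyl relayed to C8 last.

## Route

**Step 1**
Reactants: 1, 2',6'-dihydroxy-4'-methoxyacetophenone; 2, prenyl bromide (1-bromo-3-methylbut-2-ene)
Product: 3, 1-[2-hydroxy-4-methoxy-6-(3-methylbut-2-en-1-yloxy)phenyl]ethan-1-one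
Conditions: 2 (1.05 equiv), K2CO3 (1.1 equiv), acetone, reflux, 6 h
Reagents that add atoms: prenyl bromide, CC(C)=CCBr
Why: Williamson etherification of a C2-symmetric diphenol, where either OH gives the same product and the remaining OH is deactivated by its hydrogen bond to the ketone, so alkylation stops at the mono-ether.

**Step 2**
Reactants: 3; 4, N,N-dimethylformamide dimethyl acetal (DMF-DMA)
Product: 5, (E)-3-(dimethylamino)-1-[2-hydroxy-4-methoxy-6-(3-methylbut-2-en-1-yloxy)phenyl]prop-2-en-1-one
Conditions: DMF-DMA (3 equiv), toluene, 85 °C, 3 h; evaporate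
Reagents that add atoms: DMF-DMA, COC(OC)N(C)C (supplies the CH–NMe2 unit; the CH becomes C2 of the chromone)
Why: Amide-acetal condensation of the methyl ketone gives the E-enaminone, with the chelated phenol left untouched and the temperature kept well below that needed for thermal rearrangement of the aryl prenyl ether.

**Step 3**
Reactants: 5
Product: 6, 7-methoxy-5-(3-methylbut-2-en-1-yloxy)-4H-chromen-4-one
Conditions: 1 M aq HCl / CH2Cl2 (biphasic), rt, 1–2 h
Reagents that add atoms: none
Why: Acid-promoted 6-endo oxa-Michael addition of the phenol to the protonated enaminone followed by loss of Me2NH (enaminone chromone synthesis), under dilute aqueous acid at rt that an aryl prenyl ether tolerates.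

**Step 4**
Reactants: 6; 7, 4-bromo-3-methoxyphenol
Product: 8, 2-(4-hydroxy-2-methoxyphenyl)-7-methoxy-5-(3-methylbut-2-en-1-yloxy)-4H-chromen-4-one
Conditions: (i) 6, TMP2Zn·2MgCl2·2LiCl (0.6 equiv), THF, −30 °C, 1 h; (ii) 7 (1.2 equiv, pre-deprotonated with NaH, THF, 0 °C), Pd(OAc)2 (3 mol %), SPhos (6 mol %), THF, 25 → 50 °C; aq NH4Cl
Reagents that add atoms: none beyond reactant 7, COc1cc(O)ccc1Br
Why: MgCl2 bound to the C4 carbonyl/5-alkoxy chelate blocks carbonyl-directed C3 metalation and acidifies C2–H, so the TMP-zinc base zincates C2 selectively, and the resulting chromon-2-ylzinc undergoes Pd/SPhos Negishi coupling with the bromophenoxide, which has no acidic proton left and reacts much faster than Pd(0) ionises the aryl prenyl ether.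

**Step 5**
Reactants: 8
Product: 9, 5-hydroxy-2-(4-hydroxy-2-methoxyphenyl)-7-methoxy-8-(3-methylbut-2-en-1-yl)-4H-chromen-4-one
Conditions: Eu(fod)3 (15 mol %), NaHCO3 (1 equiv), PhCl, 85 °C, 16–24 h
Reagents that add atoms: none
Why: Eu(III) chelated between C4=O and O5 triggers an aromatic Claisen shift of the prenyl group to C6 (the only free ortho position, giving a 1,1-dimethylallyl dienone), which relieves strain by a Cope shift to C8 and tautomerises to the chelated 5-OH phenol (tandem para-Claisen–Cope rearrangement); C8 is flanked only by 7-OMe and the ring oxygen, so no chroman can form.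

## Compound list

1 | 2',6'-dihydroxy-4'-methoxyacetophenone | CC(=O)c1c(O)cc(OC)cc1O | starting material
2 | prenyl bromide (1-bromo-3-methylbut-2-ene) | CC(C)=CCBr | starting material
3 | 1-[2-hydroxy-4-methoxy-6-(3-methylbut-2-en-1-yloxy)phenyl]ethan-1-one | CC(=O)c1c(O)cc(OC)cc1OCC=C(C)C | intermediate
4 | N,N-dimethylformamide dimethyl acetal | COC(OC)N(C)C | starting material
5 | (E)-3-(dimethylamino)-1-[2-hydroxy-4-methoxy-6-(3-methylbut-2-en-1-yloxy)phenyl]prop-2-en-1-one | CN(C)/C=C/C(=O)c1c(O)cc(OC)cc1OCC=C(C)C | intermediate
6 | 7-methoxy-5-(3-methylbut-2-en-1-yloxy)-4H-chromen-4-one | O=c1ccoc2cc(OC)cc(OCC=C(C)C)c12 | intermediate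
7 | 4-bromo-3-methoxyphenol | COc1cc(O)ccc1Br | starting material
8 | 2-(4-hydroxy-2-methoxyphenyl)-7-methoxy-5-(3-methylbut-2-en-1-yloxy)-4H-chromen-4-one | COc1cc(O)ccc1-c1cc(=O)c2c(OCC=C(C)C)cc(OC)cc2o1 | intermediate
9 | 5-hydroxy-2-(4-hydroxy-2-methoxyphenyl)-7-methoxy-8-(3-methylbut-2-en-1-yl)-4H-chromen-4-one | COc1cc(O)ccc1-c1cc(=O)c2c(O)cc(OC)c(CC=C(C)C)c2o1 | target

## Summary

Total step count: 5, with no protecting-group steps.
Longest linear sequence: 5 (1 → 3 → 5 → 6 → 8 → 9).

Steps most likely to fail, with fallbacks:

1. **Step 4 (C2–H zincation / Negishi coupling).** Risks are C3 versus C2 metalation, sluggish oxidative addition to the electron-rich bromophenoxide, and Pd(0) cleavage of the prenyl ether. Fallback: give up the C–H coupling and bring the B ring in before closing the pyranone. Condense 3 with 4-(methoxymethoxy)-2-methoxybenzaldehyde (Claisen–Schmidt) to the 2'-hydroxychalcone, cyclise to the flavanone with NaOAc, and dehydrogenate under I2- and DDQ-free conditions (both cleave prenyl ethers). Then run step 5 and remove MOM with HCl/MeOH.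

2. **Step 5 (tandem Claisen–Cope).** Risks are arrest at the 6-(1,1-dimethylallyl) isomer and deprenylation. Fallback: install the C8 substituent by cross-coupling instead of rearrangement. Carry a 5-O-methyl (or MOM) and 4'-O-acyl flavone, iodinate at C8 with NIS (5,7-dialkoxyflavones react at C8), couple with allyl-Bpin, and cross-metathesise with 2-methyl-2-butene to the prenyl group. Finish with chelation-controlled 5-O-dealkylation (MgI2) and ester removal.

3. **Step 3 (acidic ring closure with the prenyl ether present).** Risk is acid cleavage or migration of the prenyl group. Fallback: close the ring before prenylation. Convert 1 with HCO2Et/NaH then acid into 5-hydroxy-7-methoxychromone, and O-prenylate the chelated 5-OH afterwards (prenol, PPh3, DIAD, Mitsunobu) to reach 6 without exposing the ether to acid.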